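**Retrosynthetic overview**

1. The two ketones come from one final MnO2 oxidation of two allylic alcohols. The chain is cut at C2′–C3′ into a chromene acetaldehyde and an E-vinyl iodide (Nozaki–Hiyama–Kishi coupling).
2. West half: (S)-linalool supplies the quaternary C–O centre, which is never broken. A Heck arylation of its vinyl group is followed by a photochemical ring closure that forms the aryl–O bond. The side chain is shortened through a Schenck-ene alcohol and epoxide/periodate cleavage.
3. East half: (R)-citronellyl bromide supplies C6′–C12′ and the C8′ methyl centre. Photooxygenation and oxidative transposition give the enone. C9′–OH is set on a temporary dihydropyran ring, anti to the ring methyl.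
4. C3′–C5′ come from propyne (alkylation, then zirconium-catalysed carboalumination/iodination for the E-trisubstituted alkene).
5. Rings: the benzene ring is bought. The pyran ring of the chromene is the only ring built for the target (step 4). The east dihydropyran is temporary (closed in step 8, opened in step 9).

Assumption and convention (one line): compounds 1, 3 and 12 are bought as single compounds of high purity and ee; primed locants count the side chain from the CH2 on chromene C2 (C2′ and C10′ are the ketone carbons, C8′ and C9′ the side-chain stereocentres).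

**Route**

Step 1
Reactants: 1 1-iodo-3-methoxy-5-methylbenzene
Product: 2 2-bromo-1-iodo-5-methoxy-3-methylbenzene
Conditions: NBS, MeCN, 0 °C → rt, dark
Reagents that add atoms: N-bromosuccinimide O=C1CCC(=O)N1Br
Why: Electrophilic aromatic bromination goes para to the methoxy group (the position between I and CH3), as is usual for 3,5-disubstituted anisoles; no stereocentre is involved.

Step 2
Reactants: 3 (S)-(+)-linalool
Product: 5 (3E,6S)-2,6-dimethylocta-3,7-diene-2,6-diol, via allylic hydroperoxide 4 (not isolated)
Conditions: O2, tetraphenylporphyrin (0.1 mol %), white LEDs, CH2Cl2, 0 °C; then Me2S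
Reagents that add atoms: dioxygen O=O
Why: Schenck ene reaction of singlet oxygen at the trisubstituted alkene (the vinyl group is inert) followed by reduction of the hydroperoxide; the secondary-alcohol regioisomer is removed by chromatography and the bought (S) centre is untouched.

Step 3
Reactants: 5 (3E,6S)-2,6-dimethylocta-3,7-diene-2,6-diol; 2 2-bromo-1-iodo-5-methoxy-3-methylbenzene
Product: 6 (3E,6S,7E)-8-(2-bromo-5-methoxy-3-methylphenyl)-2,6-dimethylocta-3,7-diene-2,6-diol
Conditions: Pd(OAc)2 (5 mol %), Bu4NCl, NaHCO3, DMF, 50 °C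
Reagents that add atoms: none
Why: Mizoroki–Heck reaction under Jeffery conditions: oxidative addition at C–I rather than C–Br, insertion of the monosubstituted alkene and β-hydride elimination give the E-styrene, and the quaternary carbinol offers no β-hydrogen on its own side.

Step 4
Reactants: 6 (3E,6S,7E)-8-(2-bromo-5-methoxy-3-methylphenyl)-2,6-dimethylocta-3,7-diene-2,6-diol
Product: 8 (3E)-5-[(2S)-6-methoxy-2,8-dimethyl-2H-chromen-2-yl]-2-methylpent-3-en-2-ol, via Z-alkene 7 (not isolated)
Conditions: [Ir(dF(CF3)ppy)2(dtbbpy)]PF6 (1 mol %), NiBr2·MeOCH2CH2OMe (10 mol %), dtbbpy (12 mol %), quinuclidine (10 mol %), K2CO3, MeCN, 450 nm LEDs, 30 °C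
Reagents that add atoms: none
Why: Proposed new method: the excited iridium complex converts the E-styrene into Z-isomer 7 by triplet energy transfer and, by electron transfer, also drives a nickel cycle (oxidative addition of the aryl bromide, binding of the tertiary alkoxide, oxidation to trivalent nickel, C–O reductive elimination), so only the Z isomer can close the six-membered ring and is drained from the photostationary mixture while the C–O bond of the linalool stereocentre is never broken (retention, 2S); the closest known reactions are nickel/photoredox etherification of aryl bromides with primary and secondary alcohols and sensitised E-to-Z isomerisation of styrenes, and what is new is their merger and the ring-closing use of a tertiary alcohol.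

Step 5
Reactants: 8 (3E)-5-[(2S)-6-methoxy-2,8-dimethyl-2H-chromen-2-yl]-2-methylpent-3-en-2-ol
Product: 11 2-[(2S)-6-methoxy-2,8-dimethyl-2H-chromen-2-yl]acetaldehyde, via epoxy alcohol 9 (not isolated), via triol 10 (not isolated)
Conditions: VO(acac)2 (3 mol %), t-BuOOH, CH2Cl2, 0 °C; then H5IO6 (2.5 equiv), THF/H2O, 0 °C
Reagents that add atoms: tert-butyl hydroperoxide CC(C)(C)OO; water O
Why: Hydroxyl-directed vanadium epoxidation touches only the allylic-alcohol alkene (the chromene alkene has no directing OH), and periodic acid then hydrolyses the epoxide and cleaves the glycol (Malaprade cleavage) under non-basic conditions that avoid retro-oxa-Michael opening of the chromene.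

Step 6
Reactants: 12 (R)-(−)-citronellyl bromide
Product: 14 (3E,6R)-8-bromo-2,6-dimethyloct-3-en-2-ol, via allylic hydroperoxide 13 (not isolated)
Conditions: O2, tetraphenylporphyrin (0.1 mol %), white LEDs, CH2Cl2, 0 °C; then Me2S
Reagents that add atoms: dioxygen O=O
Why: Schenck ene reaction as in step 2 gives the E tertiary allylic alcohol after reduction (the regioisomer is separated); the bought methyl-bearing centre is not touched.

Step 7
Reactants: 14 (3E,6R)-8-bromo-2,6-dimethyloct-3-en-2-ol
Product: 15 (6R)-8-bromo-2,6-dimethyloct-2-en-4-one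
Conditions: pyridinium chlorochromate (C5H5NH)[CrO3Cl] (2.5 equiv), 4 Å sieves, CH2Cl2, rt
Reagents that add atoms: pyridinium chlorochromate [O-][Cr](=O)(=O)Cl.c1cc[nH+]cc1
Why: Babler–Dauben oxidative 1,3-transposition of the tertiary allylic alcohol (chromate ester, [3,3] shift, oxidation) gives the β,β-dimethyl enone with the future C10′ carbonyl in place.

Step 8
Reactants: 15 (6R)-8-bromo-2,6-dimethyloct-2-en-4-one
Product: 17 (4S)-4-methyl-6-(2-methylprop-1-en-1-yl)-3,4-dihydro-2H-pyran, via potassium enolate 16 (not isolated)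
Conditions: KN(SiMe3)2 (1.1 equiv), THF/DMPU, −78 °C → 0 °C
Reagents that add atoms: none
Why: Kinetic α′-deprotonation and intramolecular O-alkylation of the enolate (a six-membered ring by O-attack against a four-membered ring by C-attack) give the cyclic dienol ether that serves as a ring template; the methyl centre is unchanged (the descriptor changes by priority only).

Step 9
Reactants: 17 (4S)-4-methyl-6-(2-methylprop-1-en-1-yl)-3,4-dihydro-2H-pyran
Product: 20 (5R,6S)-2,6-dimethyloct-2-ene-4,5,8-triol, via epoxide 18 (not isolated), via hemiketal 19 (not isolated)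
Conditions: dimethyldioxirane (1.05 equiv), acetone/CH2Cl2, −78 °C; then H2O/THF, NaHCO3; then NaBH4, CeCl3·7H2O, MeOH, −40 °C
Reagents that add atoms: dimethyldioxirane CC1(C)OO1; water O
Why: Rubottom-type epoxidation of the electron-rich enol-ether double bond on the face of the half-chair opposite the adjacent ring methyl (1,2-induction by the bought C8′ centre, as in glycal epoxidation) puts the new C9′–O bond trans to the methyl, which is the (R) carbinol of the target; the epoxide hydrolyses to hemiketal 19 and Luche reduction of its open-chain ketone masks C10′ as an alcohol (epimers, re-oxidised in step 15).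

Step 10
Reactants: 20 (5R,6S)-2,6-dimethyloct-2-ene-4,5,8-triol
Product: 21 (3S)-3-[(4R)-2,2-dimethyl-5-(2-methylprop-1-en-1-yl)-1,3-dioxolan-4-yl]butan-1-ol
Conditions: 2,2-dimethoxypropane, pyridinium tosylate (cat.), CH2Cl2, rt
Reagents that add atoms: 2,2-dimethoxypropane COC(C)(C)OC
Why: Thermodynamic acetonide formation takes the vicinal diol into a five-membered dioxolane and leaves the primary alcohol free.

Step 11
Reactants: 21 (3S)-3-[(4R)-2,2-dimethyl-5-(2-methylprop-1-en-1-yl)-1,3-dioxolan-4-yl]butan-1-ol
Product: 22 (4R)-4-[(2S)-4-iodobutan-2-yl]-2,2-dimethyl-5-(2-methylprop-1-en-1-yl)-1,3-dioxolane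
Conditions: I2, PPh3, imidazole, CH2Cl2, 0 °C
Reagents that add atoms: iodine II
Why: Appel-type iodination of the primary alcohol under buffered conditions that keep the acetonide.

Step 12
Reactants: 22 (4R)-4-[(2S)-4-iodobutan-2-yl]-2,2-dimethyl-5-(2-methylprop-1-en-1-yl)-1,3-dioxolane; 23 propyne
Product: 26 (4R)-4-[(2S)-hept-6-yn-2-yl]-2,2-dimethyl-5-(2-methylprop-1-en-1-yl)-1,3-dioxolane, via 1,3-dilithiopropyne 24 (not isolated), via lithium alkynide 25 (not isolated)
Conditions: propyne, n-BuLi (2 equiv per propyne), TMEDA, THF/hexane, −78 → 0 °C; then 22, −40 °C → rt; then H2O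
Reagents that add atoms: none
Why: SN2 alkylation of the propyne dianion at its more nucleophilic propargylic carbon gives the terminal alkyne after protonation and brings in C3′–C5′.

Step 13
Reactants: 26 (4R)-4-[(2S)-hept-6-yn-2-yl]-2,2-dimethyl-5-(2-methylprop-1-en-1-yl)-1,3-dioxolane
Product: 29 (1E,6S,7R)-1-iodo-2,6,10-trimethylundeca-1,9-diene-7,8-diol, via vinylalane 27 (not isolated), via iodo acetonide 28 (not isolated)
Conditions: Me3Al (3 equiv), (C5H5)2ZrCl2 (0.3 equiv), H2O (1.5 equiv), CH2Cl2, −25 °C; then I2, THF, −25 → 0 °C; then AcOH/H2O/THF, 40 °C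
Reagents that add atoms: trimethylaluminium C[Al](C)C; iodine II
Why: Negishi zirconium-catalysed carboalumination adds CH3–Al syn across the terminal alkyne with the methyl on the internal carbon, iodinolysis with retention gives the E-vinyl iodide (E geometry fixed here), and mild acid removes the acetonide.

Step 14
Reactants: 11 2-[(2S)-6-methoxy-2,8-dimethyl-2H-chromen-2-yl]acetaldehyde; 29 (1E,6S,7R)-1-iodo-2,6,10-trimethylundeca-1,9-diene-7,8-diol
Product: 30 (3E,8S,9R)-1-[(2S)-6-methoxy-2,8-dimethyl-2H-chromen-2-yl]-4,8,12-trimethyltrideca-3,11-diene-2,9,10-triol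
Conditions: CrCl2 (5 equiv), NiCl2 (2 mol %), DMSO/THF, rt
Reagents that add atoms: none
Why: Nozaki–Hiyama–Kishi coupling: the alkenylchromium reagent adds only to the aldehyde, tolerates the free diol, keeps the E geometry and is non-basic so the β-aryloxy aldehyde does not eliminate; the new C2′ carbinol (epimers) is oxidised in the next step.

Step 15
Reactants: 30 (3E,8S,9R)-1-[(2S)-6-methoxy-2,8-dimethyl-2H-chromen-2-yl]-4,8,12-trimethyltrideca-3,11-diene-2,9,10-triol
Product: 31 (3E,8S,9R)-9-hydroxy-1-[(2S)-6-methoxy-2,8-dimethyl-2H-chromen-2-yl]-4,8,12-trimethyltrideca-3,11-diene-2,10-dione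
Conditions: MnO2 (activated, 30 equiv), CH2Cl2, rt
Reagents that add atoms: none
Why: Chemoselective MnO2 oxidation of the two allylic alcohols (C2′ and C10′) leaves the saturated C9′ alcohol, and the neutral conditions avoid both C9′ epimerisation and retro-oxa-Michael opening at C2.

**Compound list**

1 | 1-iodo-3-methoxy-5-methylbenzene | COc1cc(C)cc(I)c1 | starting material
2 | 2-bromo-1-iodo-5-methoxy-3-methylbenzene | COc1cc(C)c(Br)c(I)c1 | intermediate
3 | (S)-(+)-linalool, (3S)-3,7-dimethylocta-1,6-dien-3-ol | C=C[C@@](C)(O)CCC=C(C)C | starting material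
4 | (3S,5E)-7-hydroperoxy-3,7-dimethylocta-1,5-dien-3-ol | C=C[C@@](C)(O)C/C=C/C(C)(C)OO | intermediate
5 | (3E,6S)-2,6-dimethylocta-3,7-diene-2,6-diol | C=C[C@@](C)(O)C/C=C/C(C)(C)O | intermediate
6 | (3E,6S,7E)-8-(2-bromo-5-methoxy-3-methylphenyl)-2,6-dimethylocta-3,7-diene-2,6-diol | COc1cc(C)c(Br)c(/C=C/[C@@](C)(O)C/C=C/C(C)(C)O)c1 | intermediate
7 | (3E,6S,7Z)-8-(2-bromo-5-methoxy-3-methylphenyl)-2,6-dimethylocta-3,7-diene-2,6-diol | COc1cc(C)c(Br)c(/C=C\[C@@](C)(O)C/C=C/C(C)(C)O)c1 | intermediate
8 | (3E)-5-[(2S)-6-methoxy-2,8-dimethyl-2H-chromen-2-yl]-2-methylpent-3-en-2-ol | COc1cc(C)c2c(c1)C=C[C@](C)(C/C=C/C(C)(C)O)O2 | intermediate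
9 | 2-[3-{[(2S)-6-methoxy-2,8-dimethyl-2H-chromen-2-yl]methyl}oxiran-2-yl]propan-2-ol (trans epoxide, both diastereomers) | COc1cc(C)c2c(c1)C=C[C@](C)(CC1OC1C(C)(C)O)O2 | intermediate
10 | 1-[(2S)-6-methoxy-2,8-dimethyl-2H-chromen-2-yl]-4-methylpentane-2,3,4-triol | COc1cc(C)c2c(c1)C=C[C@](C)(CC(O)C(O)C(C)(C)O)O2 | intermediate
11 | 2-[(2S)-6-methoxy-2,8-dimethyl-2H-chromen-2-yl]acetaldehyde | COc1cc(C)c2c(c1)C=C[C@](C)(CC=O)O2 | intermediate
12 | (R)-(−)-citronellyl bromide, (6R)-8-bromo-2,6-dimethyloct-2-ene | BrCC[C@H](C)CCC=C(C)C | starting material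
13 | (3E,6R)-8-bromo-2-hydroperoxy-2,6-dimethyloct-3-ene | BrCC[C@H](C)C/C=C/C(C)(C)OO | intermediate
14 | (3E,6R)-8-bromo-2,6-dimethyloct-3-en-2-ol | BrCC[C@H](C)C/C=C/C(C)(C)O | intermediate
15 | (6R)-8-bromo-2,6-dimethyloct-2-en-4-one | BrCC[C@H](C)CC(=O)C=C(C)C | intermediate
16 | potassium (6S)-8-bromo-2,6-dimethylocta-2,4-dien-4-olate | BrCC[C@H](C)C=C([O-])C=C(C)C.[K+] | intermediate
17 | (4S)-4-methyl-6-(2-methylprop-1-en-1-yl)-3,4-dihydro-2H-pyran | CC(C)=CC1=C[C@@H](C)CCO1 | intermediate
18 | (5S)-5-methyl-1-(2-methylprop-1-en-1-yl)-2,7-dioxabicyclo[4.1.0]heptane, epoxide oxygen trans to the 5-methyl group | CC(C)=C[C@]12OCC[C@H](C)[C@H]1O2 | intermediate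
19 | (3R,4S)-4-methyl-2-(2-methylprop-1-en-1-yl)oxane-2,3-diol (anomers, in equilibrium with the open-chain hydroxy ketone) | O1CC[C@H](C)[C@@H](O)C1(O)C=C(C)C | intermediate
20 | (5R,6S)-2,6-dimethyloct-2-ene-4,5,8-triol (C4 epimers) | OCC[C@H](C)[C@@H](O)C(O)C=C(C)C | intermediate
21 | (3S)-3-[(4R)-2,2-dimethyl-5-(2-methylprop-1-en-1-yl)-1,3-dioxolan-4-yl]butan-1-ol (C5 epimers) | OCC[C@H](C)[C@@H](OC1(C)C)C(O1)C=C(C)C | intermediate
22 | (4R)-4-[(2S)-4-iodobutan-2-yl]-2,2-dimethyl-5-(2-methylprop-1-en-1-yl)-1,3-dioxolane | ICC[C@H](C)[C@@H](OC1(C)C)C(O1)C=C(C)C | intermediate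
23 | propyne | CC#C | starting material
24 | 1,3-dilithiopropyne | [Li]CC#C[Li] | intermediate
25 | lithium alkynide of 26 (lithium on the terminal alkyne carbon) | [Li]C#CCCC[C@H](C)[C@@H](OC1(C)C)C(O1)C=C(C)C | intermediate
26 | (4R)-4-[(2S)-hept-6-yn-2-yl]-2,2-dimethyl-5-(2-methylprop-1-en-1-yl)-1,3-dioxolane | C#CCCC[C@H](C)[C@@H](OC1(C)C)C(O1)C=C(C)C | intermediate
27 | (E)-alkenyl(dimethyl)alane from 26 (Al on the terminal carbon, cis to the new methyl) | C[Al](C)/C=C(\C)CCC[C@H](C)[C@@H](OC1(C)C)C(O1)C=C(C)C | intermediate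
28 | (4R)-4-[(2S,6E)-7-iodo-6-methylhept-6-en-2-yl]-2,2-dimethyl-5-(2-methylprop-1-en-1-yl)-1,3-dioxolane | I/C=C(\C)CCC[C@H](C)[C@@H](OC1(C)C)C(O1)C=C(C)C | intermediate
29 | (1E,6S,7R)-1-iodo-2,6,10-trimethylundeca-1,9-diene-7,8-diol (C8 epimers) | I/C=C(\C)CCC[C@H](C)[C@@H](O)C(O)C=C(C)C | intermediate
30 | (3E,8S,9R)-1-[(2S)-6-methoxy-2,8-dimethyl-2H-chromen-2-yl]-4,8,12-trimethyltrideca-3,11-diene-2,9,10-triol (C2 and C10 epimers) | COc1cc(C)c2c(c1)C=C[C@](C)(CC(O)/C=C(\C)CCC[C@H](C)[C@@H](O)C(O)C=C(C)C)O2 | intermediate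
31 | (3E,8S,9R)-9-hydroxy-1-[(2S)-6-methoxy-2,8-dimethyl-2H-chromen-2-yl]-4,8,12-trimethyltrideca-3,11-diene-2,10-dione | COc1cc(C)c2c(c1)C=C[C@](C)(CC(=O)/C=C(\C)CCC[C@H](C)[C@@H](O)C(=O)C=C(C)C)O2 | target

**Step count**

Total: 15 steps. Longest linear sequence: 10 steps (steps 6–15, from 12). The west branch is steps 1–5 and joins at step 14.

**Three steps most likely to fail, with fallbacks**

Step 4, the new reaction. The tertiary alkoxide may be too hindered for the nickel C–O step, and the 2H-chromene product might be ring-opened by the sensitiser, which would erode the ee at C2. The fallback uses known chemistry and sets out from 6. Sensitised E-to-Z isomerisation alone (thioxanthen-9-one, 405 nm, MeCN) gives a Z-rich mixture from which 7 is isolated. A thermal palladium-catalysed intramolecular aryl etherification of the tertiary alcohol then closes the ring (Pd(OAc)2, 2-(di-tert-butylphosphino)-1,1′-binaphthyl, Cs2CO3, toluene, 70 °C) and the route is rejoined at 8. No compound outside the list is made (none F0).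

Step 8. The enolate may equilibrate to the extended dienolate and alkylate on carbon, or the bromide may eliminate. The fallback sets out from 15 and avoids enolate chemistry. KOAc in DMF at 60 °C gives (3S)-3,7-dimethyl-5-oxooct-6-en-1-yl acetate F1. K2CO3 in MeOH at 0 °C gives (6S)-8-hydroxy-2,6-dimethyloct-2-en-4-one F2, which is in equilibrium with its cyclic hemiketal. Acid-catalysed cyclodehydration (cat. pyridinium tosylate, toluene, 4 Å sieves, 80 °C) returns to the route at 17.

Step 9. This is the weakest stereocontrol in the route. A single ring methyl is the only control element for the face selectivity, so the ratio at C9′ may be only moderate, and the side-chain alkene may compete for the oxidant. The fallback switches from kinetic to thermodynamic control and sets out from crude 19 as a mixture of C9′ epimers (made with dimethyldioxirane or with OsO4 (cat.)/N-methylmorpholine N-oxide on 17). Et3N in MeOH epimerises C9′ through the enediol of the open-chain α-hydroxy ketone towards the trans-3-hydroxy-4-methyl (diequatorial) hemiketal. Reduction as before rejoins the route at 20, where remaining epimer is removed by chromatography. No new compound is made (none F0).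

**Further compounds**

F0 | step 4 | none | none
F1 | step 8 | (3S)-3,7-dimethyl-5-oxooct-6-en-1-yl acetate | CC(=O)OCC[C@H](C)CC(=O)C=C(C)C
F2 | step 8 | (6S)-8-hydroxy-2,6-dimethyloct-2-en-4-one | OCC[C@H](C)CC(=O)C=C(C)C
F0 | step 9 | none | none
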